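Ring A (the 5,6‑epoxy‑3‑hydroxycyclohexane end group, carotenoid numbering) is cut into a crotonate unit C3–C4–C5 and a unit C6–C1–C2 whose future exocyclic carbon C7 is bonded to both C2 and C6 as the carbonyl of 3,3‑dimethylcyclobutanone. The key step uses the fact that C2 and C6 both flank the quaternary C1 and that C6 bears C7: one Michael/Claisen/retro‑Claisen cascade forms C5–C6 and C2–C3, closes the six‑membered ring and releases C7 as an ester. The keto ester becomes an epoxy vinylstannane; an enyne polyenal, an actinol triflate and a bromobutenolide complete a convergent Sonogashira/aldol/Stille assembly.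

Key step: step 1

Remarks: ring A is numbered as in carotenoids (C1 CMe2, C2 CH2, C3 CHOH, C4 CH2, C5 CMe–O, C6 C–O, C7 first chain carbon); compounds 1, 22 and 26 are assumed to be catalogue compounds.

Step 1
Reactants: 1 3,3-dimethylcyclobutan-1-one; 2 methyl (E)-but-2-enoate
Product: 5 methyl 2,6,6-trimethyl-4-oxocyclohexane-1-carboxylate (racemic cis/trans mixture), via Michael adduct enolate 3 (not isolated), via bicyclic diketone 4 (not isolated)
Conditions: LiN(i-Pr)2 (1.05 equiv), THF, −78 °C; 2, −78 → 25 °C; aq. NH4Cl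
Reagents that add atoms: none
Why: Proposed new method: the lithium enolate of 1 should add 1,4 to 2 (C5–C6 bond), proton transfer gives the α′-enolate, which acylates on the pendant methyl ester (C2–C3 bond) to give the bridged diketone 4, and the methoxide just expelled attacks the strained four-membered ketone C7 of 4 so that retro-Claisen cleavage of C7–C2 delivers the cyclohexanone enolate of 5 with C7 as the methyl ester. The closest known reaction types are the Michael–Claisen [3+3] annulation of ketone enolates with enoates to cyclohexane-1,3-diones and the α,α′-annulation of cyclic ketone enamines with acryloyl chlorides followed by retro-Claisen ring enlargement of the bicyclic 1,3-dione; neither has been shown on a cyclobutanone. The six-membered ring closes by 6-exo-trig enolate C-acylation across the 1,3-positions of the puckered cyclobutanone, giving a pinane-like bicyclo[3.1.1] skeleton, and the four-membered ring then opens. The two new stereocentres C5 and C6 form without control, which is harmless because C5 becomes sp2 in step 2 and C6 in step 4. The step needs 1,4- rather than 1,2-addition, the usual course for lithium ketone enolates and crotonates at −78 °C, and cleavage of C7–C2 rather than C2–C3 or C6–C7, which is secured by the strain released on opening the cyclobutanone and by C2 being the only carbon flanked by both carbonyls.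

Step 2
Reactants: 5 methyl 2,6,6-trimethyl-4-oxocyclohexane-1-carboxylate
Product: 6 methyl 2,6,6-trimethyl-4-oxocyclohex-2-ene-1-carboxylate (racemic)
Conditions: 2-iodoxybenzoic acid (2 equiv), DMSO, 70 °C
Reagents that add atoms: none
Why: Dehydrogenation of the ketone by 2-iodoxybenzoic acid through its enol can only give the C4=C5 enone, because the other α-carbon (C2) adjoins the quaternary C1 and has no β-hydrogen.

Step 3
Reactants: 6 methyl 2,6,6-trimethyl-4-oxocyclohex-2-ene-1-carboxylate
Product: 7 methyl (4S)-4-hydroxy-2,6,6-trimethylcyclohex-2-ene-1-carboxylate (both C1 epimers)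
Conditions: (R)-2-methyl-CBS-oxazaborolidine (0.2 equiv), catecholborane, toluene, −78 °C
Reagents that add atoms: none
Why: Corey–Bakshi–Shibata reduction: the (R)-oxazaborolidine should deliver hydride to the enone carbonyl with the alkene arm as the large group, setting C3 under catalyst control in both ester epimers while the ester is untouched.

Step 4
Reactants: 7 methyl (4S)-4-hydroxy-2,6,6-trimethylcyclohex-2-ene-1-carboxylate
Product: 8 methyl (4R)-4-hydroxy-2,6,6-trimethylcyclohex-1-ene-1-carboxylate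
Conditions: t-BuOK (1.5 equiv), t-BuOH/THF, 25 °C; AcOH
Reagents that add atoms: none
Why: Base-mediated prototropic shift through the ester dienolate should move the double bond into the tetrasubstituted, ester-conjugated C5=C6 position and erase the C6 stereocentre, while the hydroxyl, held as its potassium alkoxide, is a poor leaving group for vinylogous E1cB loss (the R descriptor at C3 is only a priority change).

Step 5
Reactants: 8 methyl (4R)-4-hydroxy-2,6,6-trimethylcyclohex-1-ene-1-carboxylate
Product: 9 methyl (4R)-2,6,6-trimethyl-4-(triethylsilyloxy)cyclohex-1-ene-1-carboxylate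
Conditions: Et3SiCl, imidazole, DMF, 0 → 25 °C
Reagents that add atoms: chlorotriethylsilane, CC[Si](Cl)(CC)CC
Why: Standard silylation of the secondary alcohol protects C3–OH through the reduction, epoxidation, oxidation and olefination that follow.

Step 6
Reactants: 9 methyl (4R)-2,6,6-trimethyl-4-(triethylsilyloxy)cyclohex-1-ene-1-carboxylate
Product: 10 [(4R)-2,6,6-trimethyl-4-(triethylsilyloxy)cyclohex-1-en-1-yl]methanol
Conditions: i-Bu2AlH (2.5 equiv), CH2Cl2, −78 → 0 °C; Rochelle salt
Reagents that add atoms: none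
Why: 1,2-Reduction of the hindered conjugated ester by the aluminium hydride should give the allylic alcohol (C7–OH) needed for the directed epoxidation.

Step 7
Reactants: 10 [(4R)-2,6,6-trimethyl-4-(triethylsilyloxy)cyclohex-1-en-1-yl]methanol
Product: 11 [(1R,4S,6R)-2,2,6-trimethyl-4-(triethylsilyloxy)-7-oxabicyclo[4.1.0]heptan-1-yl]methanol (epoxide oxygen anti to the silyloxy group)
Conditions: Ti(Oi-Pr)4 (0.2 equiv), D-(−)-diethyl tartrate (0.25 equiv), t-BuOOH, 4 Å molecular sieves, CH2Cl2, −20 °C
Reagents that add atoms: tert-butyl hydroperoxide, CC(C)(C)OO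
Why: Katsuki–Sharpless asymmetric epoxidation: the D-tartrate complex should deliver oxygen to the face of C5=C6 opposite the C3 silyloxy group (reagent control matched with the steric bias), setting C5 and C6 and turning any minor enantiomer of 10 into a separable diastereomer.

Step 8
Reactants: 11 [(1R,4S,6R)-2,2,6-trimethyl-4-(triethylsilyloxy)-7-oxabicyclo[4.1.0]heptan-1-yl]methanol
Product: 12 (1S,4S,6R)-2,2,6-trimethyl-4-(triethylsilyloxy)-7-oxabicyclo[4.1.0]heptane-1-carbaldehyde
Conditions: Dess–Martin periodinane, pyridine, CH2Cl2, 0 → 25 °C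
Reagents that add atoms: none
Why: Buffered Dess–Martin oxidation converts the neopentyl-type primary alcohol into the non-enolisable epoxy aldehyde without touching the epoxide or the silyl ether.

Step 9
Reactants: 12 (1S,4S,6R)-2,2,6-trimethyl-4-(triethylsilyloxy)-7-oxabicyclo[4.1.0]heptane-1-carbaldehyde
Product: 13 tributyl{(E)-2-[(1S,4S,6R)-2,2,6-trimethyl-4-(triethylsilyloxy)-7-oxabicyclo[4.1.0]heptan-1-yl]ethenyl}stannane
Conditions: CrCl2, Bu3SnCHBr2, LiI, THF/DMF, 25 °C
Reagents that add atoms: (dibromomethyl)tributylstannane, CCCC[Sn](CCCC)(CCCC)C(Br)Br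
Why: Hodgson variant of the Takai olefination: the geminal dichromium species formed from the in situ diiodide and divalent chromium adds to the aldehyde and eliminates to the (E)-alkenylstannane (C7=C8), conditions that α,β-epoxy aldehydes tolerate.

Step 10
Reactants: 13 tributyl{(E)-2-[(1S,4S,6R)-2,2,6-trimethyl-4-(triethylsilyloxy)-7-oxabicyclo[4.1.0]heptan-1-yl]ethenyl}stannane
Product: 14 (1S,4S,6R)-2,2,6-trimethyl-1-[(E)-2-(tributylstannyl)ethenyl]-7-oxabicyclo[4.1.0]heptan-4-ol
Conditions: n-Bu4NF, THF, 0 °C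
Reagents that add atoms: none
Why: Fluoride cleaves the triethylsilyl ether while the alkenylstannane and the epoxide are inert, so that the last coupling can deliver the free C3 alcohol directly.

Step 11
Reactants: 15 (E)-3-methylpent-2-en-4-yn-1-ol
Product: 16 [(2E)-3-methylpent-2-en-4-yn-1-yl]triphenylphosphonium bromide
Conditions: PPh3·HBr, CH2Cl2/MeOH, 25 °C
Reagents that add atoms: triphenylphosphine hydrobromide, Br.P(c1ccccc1)(c1ccccc1)c1ccccc1
Why: Acid-promoted ionisation of the allylic alcohol and capture of the allyl cation at its primary terminus by the phosphine is the classical entry to allylic Wittig salts.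

Step 12
Reactants: 16 [(2E)-3-methylpent-2-en-4-yn-1-yl]triphenylphosphonium bromide; 17 (E)-4,4-dimethoxybut-2-enal
Product: 19 (2E,4E,6E)-7-methylnona-2,4,6-trien-8-ynal, via dimethyl acetal 18 (not isolated)
Conditions: NaOMe, MeOH/CH2Cl2, 0 °C; 1 M HCl, THF, 25 °C; I2 (1 mol %), CH2Cl2, 25 °C
Reagents that add atoms: water, O
Why: Wittig reaction of the semistabilised allylic ylide (formed selectively, since the phosphonium salt is far more acidic than the alkyne) with the enal, then acetal hydrolysis and brief iodine-catalysed equilibration of the new disubstituted C11′=C14′ bond to E.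

Step 13
Reactants: 19 (2E,4E,6E)-7-methylnona-2,4,6-trien-8-ynal; 20 2-(triphenyl-λ5-phosphanylidene)propanal
Product: 21 (2E,4E,6E,8E)-2,9-dimethylundeca-2,4,6,8-tetraen-10-ynal
Conditions: toluene, 80 °C
Reagents that add atoms: none
Why: Wittig reaction of the stabilised formyl ylide is E-selective and stops after one homologation because the α-methyl enal product is less reactive than 19.

Step 14
Reactants: 22 (4R,6R)-4-hydroxy-2,2,6-trimethylcyclohexan-1-one
Product: 23 (4R,6R)-4-acetoxy-2,2,6-trimethylcyclohexan-1-one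
Conditions: Ac2O, pyridine, 4-(dimethylamino)pyridine (cat.), CH2Cl2, 25 °C
Reagents that add atoms: acetic anhydride, CC(=O)OC(C)=O
Why: Acylation of the secondary alcohol installs the 3′-acetate of the target at the outset; the stereocentre is taken from the chiral pool.

Step 15
Reactants: 23 (4R,6R)-4-acetoxy-2,2,6-trimethylcyclohexan-1-one
Product: 24 (1R)-3,5,5-trimethyl-4-(trifluoromethylsulfonyloxy)cyclohex-3-en-1-yl acetate
Conditions: Tf2O, 2,6-di-tert-butyl-4-methylpyridine, CH2Cl2, 0 → 25 °C
Reagents that add atoms: trifluoromethanesulfonic anhydride, O=S(=O)(OS(=O)(=O)C(F)(F)F)C(F)(F)F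
Why: O-Triflation of the ketone under hindered-base conditions can only give the C5′=C6′ enol triflate (the other α-carbon is quaternary) and tolerates the acetate.

Step 16
Reactants: 24 (1R)-3,5,5-trimethyl-4-(trifluoromethylsulfonyloxy)cyclohex-3-en-1-yl acetate; 21 (2E,4E,6E,8E)-2,9-dimethylundeca-2,4,6,8-tetraen-10-ynal
Product: 25 (1R)-4-[(3E,5E,7E,9E)-3,10-dimethyl-11-oxoundeca-3,5,7,9-tetraen-1-yn-1-yl]-3,5,5-trimethylcyclohex-3-en-1-yl acetate
Conditions: Pd(PPh3)4 (5 mol %), CuI (10 mol %), Et3N, DMF, 25 °C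
Reagents that add atoms: none
Why: Sonogashira coupling: oxidative addition of the enol triflate to zerovalent palladium and transfer of the copper acetylide form the C6′–C7′ bond without touching the aldehyde, acetate or alkene geometries.

Step 17
Reactants: 25 (1R)-4-[(3E,5E,7E,9E)-3,10-dimethyl-11-oxoundeca-3,5,7,9-tetraen-1-yn-1-yl]-3,5,5-trimethylcyclohex-3-en-1-yl acetate; 26 3-bromofuran-2(5H)-one
Product: 29 (1R)-4-{(3E,5E,7E,9E,11Z)-11-[4-bromo-5-oxofuran-2(5H)-ylidene]-3,10-dimethylundeca-3,5,7,9-tetraen-1-yn-1-yl}-3,5,5-trimethylcyclohex-3-en-1-yl acetate, via silyloxyfuran 27 (not isolated), via silyl aldol adduct 28 (not isolated)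
Conditions: t-BuMe2SiOTf, i-Pr2NEt, CH2Cl2, −78 → 0 °C; then DBU, 25 °C
Reagents that add atoms: none
Why: Vinylogous Mukaiyama aldol addition of the in situ 2-silyloxyfuran through its C5 to the silyl-triflate-activated aldehyde, then DBU-induced E1cB loss of silanolate, should give the thermodynamically preferred (Z)-ylidenebutenolide (chain cis to the ring oxygen).

Step 18
Reactants: 14 (1S,4S,6R)-2,2,6-trimethyl-1-[(E)-2-(tributylstannyl)ethenyl]-7-oxabicyclo[4.1.0]heptan-4-ol; 29 (1R)-4-{(3E,5E,7E,9E,11Z)-11-[4-bromo-5-oxofuran-2(5H)-ylidene]-3,10-dimethylundeca-3,5,7,9-tetraen-1-yn-1-yl}-3,5,5-trimethylcyclohex-3-en-1-yl acetate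
Product: 30 pyrrhoxanthin, (3S,5R,6S,3′R)-5,6-epoxy-3,3′-dihydroxy-7′,8′-didehydro-5,6-dihydro-12′,13′,20′-trinor-β,β-caroten-19,11-olide 3′-acetate
Conditions: Pd2(dba)3 (5 mol %), AsPh3 (40 mol %), N-methylpyrrolidone, 25–40 °C, dark
Reagents that add atoms: none
Why: Stille coupling: oxidative addition of the 3-bromobutenolide to zerovalent palladium, transmetalation of the alkenylstannane with retention of the E geometry and reductive elimination form the C8–C9 bond under neutral conditions that leave epoxide, free hydroxyl, acetate and polyene untouched.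

Compound list
1 | 3,3-dimethylcyclobutan-1-one | CC1(C)CC(=O)C1 | starting material
2 | methyl (E)-but-2-enoate | C/C=C/C(=O)OC | starting material
3 | methyl 3-(2,2-dimethyl-4-oxocyclobutyl)butanoate (lithium enolate in the flask) | COC(=O)CC(C)C1C(=O)CC1(C)C | intermediate
4 | 4,7,7-trimethylbicyclo[3.1.1]heptane-2,6-dione | CC1CC(=O)C2C(=O)C1C2(C)C | intermediate
5 | methyl 2,6,6-trimethyl-4-oxocyclohexane-1-carboxylate (racemic, cis/trans) | COC(=O)C1C(C)CC(=O)CC1(C)C | intermediate
6 | methyl 2,6,6-trimethyl-4-oxocyclohex-2-ene-1-carboxylate (racemic) | COC(=O)C1C(C)=CC(=O)CC1(C)C | intermediate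
7 | methyl (4S)-4-hydroxy-2,6,6-trimethylcyclohex-2-ene-1-carboxylate (C1 epimers) | COC(=O)C1C(C)=C[C@@H](O)CC1(C)C | intermediate
8 | methyl (4R)-4-hydroxy-2,6,6-trimethylcyclohex-1-ene-1-carboxylate | COC(=O)C1=C(C)C[C@@H](O)CC1(C)C | intermediate
9 | methyl (4R)-2,6,6-trimethyl-4-(triethylsilyloxy)cyclohex-1-ene-1-carboxylate | COC(=O)C1=C(C)C[C@@H](O[Si](CC)(CC)CC)CC1(C)C | intermediate
10 | [(4R)-2,6,6-trimethyl-4-(triethylsilyloxy)cyclohex-1-en-1-yl]methanol | OCC1=C(C)C[C@@H](O[Si](CC)(CC)CC)CC1(C)C | intermediate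
11 | [(1R,4S,6R)-2,2,6-trimethyl-4-(triethylsilyloxy)-7-oxabicyclo[4.1.0]heptan-1-yl]methanol | OC[C@@]12O[C@]1(C)C[C@@H](O[Si](CC)(CC)CC)CC2(C)C | intermediate
12 | (1S,4S,6R)-2,2,6-trimethyl-4-(triethylsilyloxy)-7-oxabicyclo[4.1.0]heptane-1-carbaldehyde | O=C[C@@]12O[C@]1(C)C[C@@H](O[Si](CC)(CC)CC)CC2(C)C | intermediate
13 | tributyl{(E)-2-[(1S,4S,6R)-2,2,6-trimethyl-4-(triethylsilyloxy)-7-oxabicyclo[4.1.0]heptan-1-yl]ethenyl}stannane | CCCC[Sn](CCCC)(CCCC)/C=C/[C@@]12O[C@]1(C)C[C@@H](O[Si](CC)(CC)CC)CC2(C)C | intermediate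
14 | (1S,4S,6R)-2,2,6-trimethyl-1-[(E)-2-(tributylstannyl)ethenyl]-7-oxabicyclo[4.1.0]heptan-4-ol | CCCC[Sn](CCCC)(CCCC)/C=C/[C@@]12O[C@]1(C)C[C@@H](O)CC2(C)C | intermediate
15 | (E)-3-methylpent-2-en-4-yn-1-ol | C#C/C(C)=C/CO | starting material
16 | [(2E)-3-methylpent-2-en-4-yn-1-yl]triphenylphosphonium bromide | C#C/C(C)=C/C[P+](c1ccccc1)(c1ccccc1)c1ccccc1.[Br-] | intermediate
17 | (E)-4,4-dimethoxybut-2-enal | COC(OC)/C=C/C=O | starting material
18 | (3E,5E,7E)-9,9-dimethoxy-3-methylnona-3,5,7-trien-1-yne (5E/5Z mixture before equilibration) | C#C/C(C)=C/C=C/C=C/C(OC)OC | intermediate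
19 | (2E,4E,6E)-7-methylnona-2,4,6-trien-8-ynal | C#C/C(C)=C/C=C/C=C/C=O | intermediate
20 | 2-(triphenyl-λ5-phosphanylidene)propanal | CC(C=O)=P(c1ccccc1)(c1ccccc1)c1ccccc1 | starting material
21 | (2E,4E,6E,8E)-2,9-dimethylundeca-2,4,6,8-tetraen-10-ynal | C#C/C(C)=C/C=C/C=C/C=C(C)/C=O | intermediate
22 | (4R,6R)-4-hydroxy-2,2,6-trimethylcyclohexan-1-one (actinol) | O[C@@H]1C[C@@H](C)C(=O)C(C)(C)C1 | starting material
23 | (4R,6R)-4-acetoxy-2,2,6-trimethylcyclohexan-1-one | CC(=O)O[C@@H]1C[C@@H](C)C(=O)C(C)(C)C1 | intermediate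
24 | (1R)-3,5,5-trimethyl-4-(trifluoromethylsulfonyloxy)cyclohex-3-en-1-yl acetate | CC(=O)O[C@@H]1CC(C)=C(OS(=O)(=O)C(F)(F)F)C(C)(C)C1 | intermediate
25 | (1R)-4-[(3E,5E,7E,9E)-3,10-dimethyl-11-oxoundeca-3,5,7,9-tetraen-1-yn-1-yl]-3,5,5-trimethylcyclohex-3-en-1-yl acetate | CC(=O)O[C@@H]1CC(C)=C(C#C/C(C)=C/C=C/C=C/C=C(C)/C=O)C(C)(C)C1 | intermediate
26 | 3-bromofuran-2(5H)-one | BrC1=CCOC1=O | starting material
27 | 3-bromo-2-(tert-butyldimethylsilyloxy)furan | CC(C)(C)[Si](C)(C)Oc1occc1Br | intermediate
28 | (1R)-4-[(3E,5E,7E,9E)-11-(4-bromo-5-oxo-2,5-dihydrofuran-2-yl)-11-(tert-butyldimethylsilyloxy)-3,10-dimethylundeca-3,5,7,9-tetraen-1-yn-1-yl]-3,5,5-trimethylcyclohex-3-en-1-yl acetate (diastereomer mixture) | CC(=O)O[C@@H]1CC(C)=C(C#C/C(C)=C/C=C/C=C/C=C(C)/C(O[Si](C)(C)C(C)(C)C)C2OC(=O)C(Br)=C2)C(C)(C)C1 | intermediate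
29 | (1R)-4-{(3E,5E,7E,9E,11Z)-11-[4-bromo-5-oxofuran-2(5H)-ylidene]-3,10-dimethylundeca-3,5,7,9-tetraen-1-yn-1-yl}-3,5,5-trimethylcyclohex-3-en-1-yl acetate | CC(=O)O[C@@H]1CC(C)=C(C#C/C(C)=C/C=C/C=C/C=C(C)/C=C2C=C(Br)C(=O)O/2)C(C)(C)C1 | intermediate
30 | pyrrhoxanthin | CC(=O)O[C@@H]1CC(C)=C(C#C/C(C)=C/C=C/C=C/C=C(C)/C=C2C=C(/C=C/[C@@]34O[C@]3(C)C[C@@H](O)CC4(C)C)C(=O)O/2)C(C)(C)C1 | target

Total step count: 18 steps. Longest linear sequence: 11 steps (steps 1–10, then step 18).

Steps most likely to fail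

1. Step 1 (Proposed new method). The Michael adduct enolate may fail to close onto the ester to give the strained bridged diketone, or the cyclobutanone enolate may be lost to self-aldol condensation and 1,2-addition before the cascade starts. The fallback uses known Michael–Dieckmann chemistry, sets out from 2 and returns at 5. Commercial 3,3-dimethylpentanedioic acid is esterified (2-methylpropene, H2SO4 cat.) to di-tert-butyl 3,3-dimethylpentanedioate F1. Its lithium enolate (LiN(i-Pr)2, THF, −78 °C) adds 1,4 to 2, and after addition of t-BuOK/t-BuOH the second ester α-carbon closes onto the methyl ester, the tert-butyl esters being inert as acceptors, to give di-tert-butyl 2,2,4-trimethyl-6-oxocyclohexane-1,3-dicarboxylate F2; the same two ring bonds are formed. CF3CO2H removes both tert-butyl groups and the β-keto acid loses CO2 to give 2,6,6-trimethyl-4-oxocyclohexane-1-carboxylic acid F3, which Me3SiCHN2/MeOH converts into 5.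

2. Step 4. The dienolate that carries the double-bond shift may instead expel the C3 oxygen (vinylogous E1cB dehydration to the cyclohexadiene ester), or the conjugated isomer may not dominate at equilibrium. The fallback avoids any dienolate, sets out from 7 and returns at 9. Silylation (Et3SiCl, imidazole) gives methyl (4S)-2,6,6-trimethyl-4-(triethylsilyloxy)cyclohex-2-ene-1-carboxylate F4. Hydrogenation (H2, Rh/Al2O3) gives methyl (4R)-2,6,6-trimethyl-4-(triethylsilyloxy)cyclohexane-1-carboxylate F5. The ester enolate (LiN(i-Pr)2, THF, −78 °C) is selenenylated with PhSeBr, anti to the neighbouring methyl group, to give methyl (4R)-2,6,6-trimethyl-1-(phenylselanyl)-4-(triethylsilyloxy)cyclohexane-1-carboxylate F6. Oxidation (H2O2, pyridine) and syn-elimination of the selenoxide toward the only β-hydrogen (on C5) give 9.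

3. Step 17. The long, electron-rich polyenal may add sluggishly to the silyloxyfuran, and the silyl triflate/DBU sequence may erode the Z geometry of the ylidene bond or degrade the polyene. The fallback builds the butenolide by palladium/copper-catalysed coupling–lactonisation, sets out from 21 and returns at 29. Homologation of 21 with dimethyl (1-diazo-2-oxopropyl)phosphonate (K2CO3, MeOH; Ohira–Bestmann) gives the symmetric (3E,5E,7E,9E)-3,10-dimethyldodeca-3,5,7,9-tetraene-1,11-diyne F7. Sonogashira coupling of an excess of F7 with 24 (Pd(PPh3)4, CuI, Et3N) gives (1R)-4-[(3E,5E,7E,9E)-3,10-dimethyldodeca-3,5,7,9-tetraene-1,11-diyn-1-yl]-3,5,5-trimethylcyclohex-3-en-1-yl acetate F8. Tandem Sonogashira coupling/5-exo-dig lactonisation of F8 with (E)-2,3-dibromoprop-2-enoic acid (Pd(PPh3)2Cl2, CuI, Et3N, MeCN) gives 29.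

Further compounds
F1 | step 1 | di-tert-butyl 3,3-dimethylpentanedioate | CC(C)(C)OC(=O)CC(C)(C)CC(=O)OC(C)(C)C
F2 | step 1 | di-tert-butyl 2,2,4-trimethyl-6-oxocyclohexane-1,3-dicarboxylate | CC1CC(=O)C(C(=O)OC(C)(C)C)C(C)(C)C1C(=O)OC(C)(C)C
F3 | step 1 | 2,6,6-trimethyl-4-oxocyclohexane-1-carboxylic acid | CC1CC(=O)CC(C)(C)C1C(O)=O
F4 | step 4 | methyl (4S)-2,6,6-trimethyl-4-(triethylsilyloxy)cyclohex-2-ene-1-carboxylate | COC(=O)C1C(C)=C[C@@H](O[Si](CC)(CC)CC)CC1(C)C
F5 | step 4 | methyl (4R)-2,6,6-trimethyl-4-(triethylsilyloxy)cyclohexane-1-carboxylate | COC(=O)C1C(C)C[C@@H](O[Si](CC)(CC)CC)CC1(C)C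
F6 | step 4 | methyl (4R)-2,6,6-trimethyl-1-(phenylselanyl)-4-(triethylsilyloxy)cyclohexane-1-carboxylate | COC(=O)C1([Se]c2ccccc2)C(C)C[C@@H](O[Si](CC)(CC)CC)CC1(C)C
F7 | step 17 | (3E,5E,7E,9E)-3,10-dimethyldodeca-3,5,7,9-tetraene-1,11-diyne | C#C/C(C)=C/C=C/C=C/C=C(C)/C#C
F8 | step 17 | (1R)-4-[(3E,5E,7E,9E)-3,10-dimethyldodeca-3,5,7,9-tetraene-1,11-diyn-1-yl]-3,5,5-trimethylcyclohex-3-en-1-yl acetate | CC(=O)O[C@@H]1CC(C)=C(C#C/C(C)=C/C=C/C=C/C=C(C)/C#C)C(C)(C)C1
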